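The route rests on disconnecting the C2–C3 bond of the pyrrole, the bond between the ester-bearing carbon and the carbon that carries the C23 chain. N1–C2–CO2Me is then glycine methyl ester, and C3–C4–C5 plus the chain is (E)-hexacos-2-enal. The key step condenses the two, lets the resulting N-alkenylidene glycinate close as a 2-azapentadienyl anion (vinyl azomethine ylide) by 6π 1,5-electrocyclisation, and aromatises the pyrroline with Cu(II) in the same flask. One operation thus forms the ring, fixes the 2,3-substitution pattern with free C4–H and C5–H, and installs the ester. The precursor is a linear enal made from 1-tetracosanol in two steps.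

Key step: step 3

Remark: the target has no stereocentre and no stereogenic double bond, so it is achiral and no enantiomer has to be selected; the chain is read as n-tricosyl (C23).

Step 1
Reactants: 1 1-tetracosanol
Product: 2 tetracosanal
Conditions: TEMPO (10 mol %), PhI(OAc)2 (1.1 equiv), CH2Cl2, 35 °C
Reagents that add atoms: none
Why: Oxoammonium (TEMPO/PhI(OAc)2) oxidation of a primary alcohol should stop at the aldehyde in anhydrous medium, and gentle warming keeps the waxy alcohol in solution.

Step 2
Reactants: 2 tetracosanal
Product: 3 (E)-hexacos-2-enal
Conditions: Ph3P=CHCHO (1.1 equiv), toluene, 80 °C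
Reagents that add atoms: (triphenylphosphoranylidene)acetaldehyde, O=CC=P(c1ccccc1)(c1ccccc1)c1ccccc1
Why: Wittig olefination with the stabilised formyl ylide should give the E-enal, and the aliphatic aldehyde is more electrophilic than the product enal, which favours a single two-carbon homologation.

Step 3
Reactants: 3 (E)-hexacos-2-enal; 4 glycine methyl ester hydrochloride
Product: 7 methyl 3-tricosyl-1H-pyrrole-2-carboxylate, via glycinate imine 5 (not isolated), via 1-pyrroline 6 (not isolated)
Conditions: 4 (1.5 equiv), 4 Å MS, pyridine (0.03 M), rt then 110 °C; then Cu(OAc)2 (2.2 equiv), 110 °C
Reagents that add atoms: none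
Why: Proposed new method: condensation of 3 with the amine gives 1-azadiene 5, whose glycine CH2 (flanked by ester and C=N) loses a proton in hot pyridine to a 2-azapentadienyl anion, or shifts it to nitrogen to give the N-H vinyl azomethine ylide; either species holds 6 π-electrons on the five atoms C(CO2Me)-N-CH-CH-CH(R) and should close by thermal disrotatory 1,5-electrocyclisation, forming the C2-C3 bond and the N-ring at once to give pyrroline 6 after proton transfer, which Cu(II) then dehydrogenates by single-electron oxidation of its C2 aza-enolate with aromatisation as driving force. The closest known reaction type is the one-pot electrocyclisation/oxidation of glycine ester imines of aryl enones to pyrrole-2-carboxylates, together with the 1,5-dipolar electrocyclisation of vinyl azomethine ylides; the label is used because an enolisable, purely aliphatic enal aldimine is not known to have been shown in it. The ring closes as a pentadienyl-anion-type 6π electrocyclisation (formally 5-endo-trig, allowed here because it is pericyclic). No stereocentre has to be controlled: C2 and C3 of 6 are stereogenic only transiently and both are erased on aromatisation. Regiochemistry is fixed by connectivity, since the ester-bearing carbon can bond only to the former β-carbon that carries the C23 chain, leaving the former C2 and C1 of the enal as the free C4-H and C5-H. The step needs 1,2-condensation and intramolecular closure ahead of aza-Michael addition, γ-deprotonation to a dienamine and intermolecular [3+2] dimerisation, plus access to the U-shaped geometry with the glycine carbon syn to the vinyl group; imine formation over sieves at room temperature before heating, high dilution and the thermal E/Z mobility of the aldimine and its delocalised anion are relied on for this.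

Compound list
1 | 1-tetracosanol | CCCCCCCCCCCCCCCCCCCCCCCCO | starting material
2 | tetracosanal | CCCCCCCCCCCCCCCCCCCCCCCC=O | intermediate
3 | (E)-hexacos-2-enal | CCCCCCCCCCCCCCCCCCCCCCC/C=C/C=O | intermediate
4 | glycine methyl ester hydrochloride (methyl 2-aminoacetate hydrochloride) | Cl.NCC(=O)OC | starting material
5 | methyl N-[(2E)-hexacos-2-en-1-ylidene]glycinate | CCCCCCCCCCCCCCCCCCCCCCC/C=C/C=N/CC(=O)OC | intermediate
6 | methyl 3-tricosyl-3,4-dihydro-2H-pyrrole-2-carboxylate (racemic, mixture of C2/C3 diastereomers) | CCCCCCCCCCCCCCCCCCCCCCCC1CC=NC1C(=O)OC | intermediate
7 | methyl 3-tricosyl-1H-pyrrole-2-carboxylate | CCCCCCCCCCCCCCCCCCCCCCCc1cc[nH]c1C(=O)OC | target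

Total step count: 3. Longest linear sequence: 3 steps (1 → 2 → 3 → 7).

Steps most likely to fail

Step 3. The aldimine may be consumed before ring closure by tautomerisation through its γ-CH2 to a dienamine and oligomerisation, by aza-Michael addition, or by intermolecular cycloaddition. It may also fail to reach the syn geometry needed for 1,5-closure. The fallback uses known chemistry, sets out from 2 and comes back at 7. A nitroaldol (Henry) addition of nitromethane to 2 (cat. KOtBu, THF/t-BuOH, 30 °C) should give 1-nitropentacosan-2-ol F1. Acetylation (Ac2O, cat. DMAP, CH2Cl2) should give 1-nitropentacosan-2-yl acetate F2. Treatment of this with methyl isocyanoacetate and DBU (2.2 equiv) in THF should eliminate acetic acid to the nitroalkene in situ and effect a Barton–Zard pyrrole synthesis. The isocyanoacetate carbon adds to the chain-bearing carbon, the nitronate closes onto the isocyanide, and loss of nitrite with aromatisation should give 7 with the chain at C3.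

Step 2. The product enal may react again with the ylide to give the dienal and higher vinylogues, while slow olefination leaves time for aldol self-condensation of the aldehyde at 80 °C. The fallback sets out from 2 and comes back at 3. A Horner–Wadsworth–Emmons reaction with triethyl phosphonoacetate (NaH, THF, 0 °C to 40 °C) should give ethyl (E)-hexacos-2-enoate F3. DIBAL-H reduction (2.2 equiv, toluene, −20 to 0 °C) should give (E)-hexacos-2-en-1-ol F4. Allylic oxidation with MnO2 (CHCl3, rt) should then give 3.

Step 1. Poor solubility of the waxy alcohol may leave the oxidation incomplete. Hemiacetal formation between product and unreacted alcohol, followed by oxidation, would divert material to the wax ester. The fallback sets out from 1 and comes back at 2. Tosylation (TsCl, pyridine, CHCl3, 40 °C) should give tetracosyl 4-methylbenzenesulfonate F5. Kornblum oxidation of the molten sulfonate (DMSO, NaHCO3, 150 °C, short reaction time under N2) should then give 2 by displacement with DMSO and base-induced collapse of the alkoxysulfonium salt.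

Further compounds
F1 | step 3 | 1-nitropentacosan-2-ol (racemic) | CCCCCCCCCCCCCCCCCCCCCCCC(O)C[N+](=O)[O-]
F2 | step 3 | 1-nitropentacosan-2-yl acetate (racemic) | CCCCCCCCCCCCCCCCCCCCCCCC(OC(C)=O)C[N+](=O)[O-]
F3 | step 2 | ethyl (E)-hexacos-2-enoate | CCCCCCCCCCCCCCCCCCCCCCC/C=C/C(=O)OCC
F4 | step 2 | (E)-hexacos-2-en-1-ol | CCCCCCCCCCCCCCCCCCCCCCC/C=C/CO
F5 | step 1 | tetracosyl 4-methylbenzenesulfonate | CCCCCCCCCCCCCCCCCCCCCCCCOS(=O)(=O)c1ccc(C)cc1
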